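**Plan**

- Retrosynthesis: after removal of the two benzyl groups and the O2 methyl group, ring B is cut at C1–C2 and C2–C3 (C2 goes back to carbon monoxide) and the aryl ester oxygen is returned from C4 to C5. This opens ring B to a 3-acyloxy-1,4-enyne that already carries ring A as its ester.
- Enabling feature: ring B is a resorcinol in which O4 bears the ring A acyl group and O2 sits on the carbon between C1 and C3. This is the 1,3-dioxygen pattern left by a 1,2-acyloxy shift plus one inserted CO.
- The enyne ester is cut at its alkyl C–O bond (ring A acid and propargylic alcohol), the alcohol at the alkyne–carbinol bond, and the formyl enoate at its C=C bond (heptanal and benzyl glyoxylate).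
- Forward: the ring A acid is made from olivetol in four steps and the enyne alcohol in three. Esterification joins them, ring B (the only ring formed) is built by rhodium-catalysed carbonylation, and O-methylation and hydrogenolysis finish.
- Stereochemistry: the target is achiral. The E enoate geometry comes from the thermodynamically controlled condensation, and the racemic carbinol centre disappears on aromatisation.

Key step: step 9

Remark on the chemistry: benzyl glyoxylate is used as the free aldehyde (hydrate and oligomers cracked on distillation); the carbinol carbon of 7 and 15 is racemic throughout.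

**Step 1**
Reactants: 1 dibenzyl L-tartrate
Product: 2 benzyl glyoxylate
Conditions: H5IO6, Et2O, rt; distil
Reagents that add atoms: none
Why: Periodic acid glycol cleavage (Malaprade oxidation) splits the C2–C3 bond of the tartrate into two glyoxylate units and leaves the benzyl esters alone.

**Step 2**
Reactants: 2 benzyl glyoxylate; 3 heptanal
Product: 5 benzyl (E)-3-formyloct-2-enoate, via aldol adduct 4 (not isolated)
Conditions: Bu2NH (0.2 equiv), AcOH (0.2 equiv), toluene, 80 °C, slow addition of 3 to excess 2
Reagents that add atoms: none
Why: Secondary-amine-catalysed cross-aldol condensation (Mannich-type enamine addition to the far more electrophilic glyoxylate, then E1cB loss of water from 4), in which the E isomer with formyl trans to the ester is the thermodynamic product reached by equilibration under the amine salt.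

**Step 3**
Reactants: 5 benzyl (E)-3-formyloct-2-enoate; 6 ethynylmagnesium bromide
Product: 7 benzyl (E)-4-hydroxy-3-pentylhex-2-en-5-ynoate (racemic)
Conditions: THF, −78 → −20 °C; then H2O, aq. NH4Cl
Reagents that add atoms: none
Why: Grignard 1,2-addition to the aldehyde, which at low temperature is far more electrophilic than the conjugated benzyl ester; the new carbinol centre is racemic, which is harmless because it becomes an aromatic CH in step 9.

**Step 4**
Reactants: 8 olivetol (5-pentylbenzene-1,3-diol)
Product: 10 2,4-dihydroxy-6-pentylbenzaldehyde, via iminium chloride 9 (not isolated)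
Conditions: POCl3, DMF, 0 °C → rt; then H2O, 50 °C
Reagents that add atoms: N,N-dimethylformamide, CN(C)C=O; water, O
Why: Vilsmeier–Haack formylation of the resorcinol ring should go, as usual for 5-alkylresorcinols, para to one hydroxyl and next to the alkyl chain, and the aqueous work-up hydrolyses iminium salt 9 to the aldehyde.

**Step 5**
Reactants: 10 2,4-dihydroxy-6-pentylbenzaldehyde
Product: 11 4-(benzyloxy)-2-hydroxy-6-pentylbenzaldehyde
Conditions: BnBr (1.05 equiv), NaHCO3, KI (cat.), MeCN, 80 °C
Reagents that add atoms: benzyl bromide, BrCc1ccccc1
Why: Williamson etherification under a weak base, which ionises only the 4-hydroxyl because the 2-hydroxyl is held in a hydrogen bond to the aldehyde.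

**Step 6**
Reactants: 11 4-(benzyloxy)-2-hydroxy-6-pentylbenzaldehyde
Product: 12 4-(benzyloxy)-2-methoxy-6-pentylbenzaldehyde
Conditions: MeI, K2CO3, DMF, rt → 40 °C
Reagents that add atoms: iodomethane, CI
Why: Williamson O-methylation of the remaining chelated phenol, for which carbonate in DMF is basic enough.

**Step 7**
Reactants: 12 4-(benzyloxy)-2-methoxy-6-pentylbenzaldehyde
Product: 13 4-(benzyloxy)-2-methoxy-6-pentylbenzoic acid
Conditions: NaClO2, NaH2PO4, 2-methyl-2-butene, t-BuOH/H2O, rt
Reagents that add atoms: sodium chlorite, [Na+].[O-]Cl=O
Why: Pinnick oxidation converts the hindered aldehyde into the acid under buffered conditions, while 2-methyl-2-butene traps HOCl so that the electron-rich ring is not chlorinated.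

**Step 8**
Reactants: 13 4-(benzyloxy)-2-methoxy-6-pentylbenzoic acid; 7 benzyl (E)-4-hydroxy-3-pentylhex-2-en-5-ynoate
Product: 15 benzyl (E)-4-{[4-(benzyloxy)-2-methoxy-6-pentylbenzoyl]oxy}-3-pentylhex-2-en-5-ynoate (racemic), via acid chloride 14 (not isolated)
Conditions: (COCl)2, DMF (cat.), CH2Cl2, 0 °C → rt; evaporate; then 7, pyridine, DMAP (0.2 equiv), CH2Cl2, 0 °C → rt
Reagents that add atoms: none
Why: Acid chloride formation with oxalyl chloride/DMF followed by DMAP-catalysed acylation of the secondary alcohol, with pyridine as a base too weak to remove the acidic propargylic hydrogen of the product.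

**Step 9**
Reactants: 15 benzyl (E)-4-{[4-(benzyloxy)-2-methoxy-6-pentylbenzoyl]oxy}-3-pentylhex-2-en-5-ynoate; 16 carbon monoxide
Product: 18 benzyl 4-{[4-(benzyloxy)-2-methoxy-6-pentylbenzoyl]oxy}-2-hydroxy-6-pentylbenzoate, via cyclohexadienone 17 (not isolated)
Conditions: [Rh(CO)2Cl]2 (5 mol %), CO (20 atm), ClCH2CH2Cl, 80 °C
Reagents that add atoms: none
Why: Proposed new method: monovalent rhodium of [Rh(CO)2Cl]2 activates the terminal alkyne of 15, the aroyl carbonyl oxygen attacks the internal alkyne carbon in a 5-exo sense and the acyloxy group shifts from the carbinol carbon to that carbon (1,2-shift via a dioxolenylium), which leaves a rhodium vinylcarbene conjugated with the enoate. This metallatriene closes by 6π electrocyclisation onto the enoate α-carbon to a rhodacyclohexadiene, CO inserts and reductive elimination forms the second bond to the new carbonyl carbon (the equivalent path is CO capture to a dienylketene and its 6π closure), so ring B closes in a (5+1) mode with CO as C2 between the former alkyne terminus (C3) and the enoate α-carbon (C1). The closest known reaction is the [Rh(CO)2Cl]2-catalysed (5+1) carbonylation of 3-acyloxy-1,4-enynes bearing alkyl-substituted alkenes to resorcinol monoesters; new here are the ester on the alkene terminus, which electrocyclisations of dienylketenes are known to tolerate, and the doubly ortho-substituted aroyl migrating group. Dienone 17 is a cyclic β-keto ester and enolises to salicylate 18, so its single sp3 carbon and the racemic carbinol carbon of 15 both end as aromatic carbons and no stereocentre needs control. The step needs the 1,2-shift to win over the 1,3-shift to an allenyl ester, which the unsubstituted alkyne terminus and the electron-rich aroyl carbonyl secure, and an unencumbered alkene terminus, which the E geometry secures by pointing hydrogen and not the ester toward the carbene carbon. Since the five enyne carbons are already in ring order, the ring A acyl group can only arrive on O4 and the CO-derived hydroxyl on C2.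

**Step 10**
Reactants: 18 benzyl 4-{[4-(benzyloxy)-2-methoxy-6-pentylbenzoyl]oxy}-2-hydroxy-6-pentylbenzoate
Product: 19 benzyl 4-{[4-(benzyloxy)-2-methoxy-6-pentylbenzoyl]oxy}-2-methoxy-6-pentylbenzoate
Conditions: MeI, K2CO3, DMF, rt
Reagents that add atoms: iodomethane, CI
Why: Williamson O-methylation of the salicylate-type phenol, to which the hindered aryl ester between the rings and the benzyl ester are inert under anhydrous carbonate, while the meta relation of O2 and O4 excludes acyl migration.

**Step 11**
Reactants: 19 benzyl 4-{[4-(benzyloxy)-2-methoxy-6-pentylbenzoyl]oxy}-2-methoxy-6-pentylbenzoate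
Product: 20 4-O-demethylplanaic acid
Conditions: H2 (1 atm), 10% Pd/C, EtOAc, rt
Reagents that add atoms: none
Why: Catalytic hydrogenolysis removes the benzyl ether and the benzyl ester in one operation and leaves the aryl ester, the methyl ethers and both rings untouched.

**Compound list**

1 | dibenzyl L-tartrate, (2R,3R) | O=C(OCc1ccccc1)[C@H](O)[C@@H](O)C(=O)OCc1ccccc1 | starting material
2 | benzyl glyoxylate | O=CC(=O)OCc1ccccc1 | intermediate
3 | heptanal | CCCCCCC=O | starting material
4 | benzyl 3-formyl-2-hydroxyoctanoate (aldol adduct, mixture of diastereomers) | CCCCCC(C=O)C(O)C(=O)OCc1ccccc1 | intermediate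
5 | benzyl (E)-3-formyloct-2-enoate (= benzyl (E)-4-oxo-3-pentylbut-2-enoate) | O=C/C(CCCCC)=C/C(=O)OCc1ccccc1 | intermediate
6 | ethynylmagnesium bromide | C#C[Mg]Br | starting material
7 | benzyl (E)-4-hydroxy-3-pentylhex-2-en-5-ynoate (racemic) | C#CC(O)/C(CCCCC)=C/C(=O)OCc1ccccc1 | intermediate
8 | olivetol (5-pentylbenzene-1,3-diol) | CCCCCc1cc(O)cc(O)c1 | starting material
9 | N-[(2,4-dihydroxy-6-pentylphenyl)methylidene]-N-methylmethanaminium chloride | CCCCCc1cc(O)cc(O)c1C=[N+](C)C.[Cl-] | intermediate
10 | 2,4-dihydroxy-6-pentylbenzaldehyde | CCCCCc1cc(O)cc(O)c1C=O | intermediate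
11 | 4-(benzyloxy)-2-hydroxy-6-pentylbenzaldehyde | CCCCCc1cc(OCc2ccccc2)cc(O)c1C=O | intermediate
12 | 4-(benzyloxy)-2-methoxy-6-pentylbenzaldehyde | CCCCCc1cc(OCc2ccccc2)cc(OC)c1C=O | intermediate
13 | 4-(benzyloxy)-2-methoxy-6-pentylbenzoic acid | CCCCCc1cc(OCc2ccccc2)cc(OC)c1C(=O)O | intermediate
14 | 4-(benzyloxy)-2-methoxy-6-pentylbenzoyl chloride | CCCCCc1cc(OCc2ccccc2)cc(OC)c1C(=O)Cl | intermediate
15 | benzyl (E)-4-{[4-(benzyloxy)-2-methoxy-6-pentylbenzoyl]oxy}-3-pentylhex-2-en-5-ynoate (racemic) | C#CC(OC(=O)c1c(CCCCC)cc(OCc2ccccc2)cc1OC)/C(CCCCC)=C/C(=O)OCc1ccccc1 | intermediate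
16 | carbon monoxide | [C-]#[O+] | starting material
17 | benzyl 4-{[4-(benzyloxy)-2-methoxy-6-pentylbenzoyl]oxy}-2-oxo-6-pentylcyclohexa-3,5-diene-1-carboxylate (racemic keto tautomer of 18) | O=C1C=C(OC(=O)c2c(CCCCC)cc(OCc3ccccc3)cc2OC)C=C(CCCCC)C1C(=O)OCc1ccccc1 | intermediate
18 | benzyl 4-{[4-(benzyloxy)-2-methoxy-6-pentylbenzoyl]oxy}-2-hydroxy-6-pentylbenzoate | CCCCCc1cc(OC(=O)c2c(CCCCC)cc(OCc3ccccc3)cc2OC)cc(O)c1C(=O)OCc1ccccc1 | intermediate
19 | benzyl 4-{[4-(benzyloxy)-2-methoxy-6-pentylbenzoyl]oxy}-2-methoxy-6-pentylbenzoate | CCCCCc1cc(OC(=O)c2c(CCCCC)cc(OCc3ccccc3)cc2OC)cc(OC)c1C(=O)OCc1ccccc1 | intermediate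
20 | 4-O-demethylplanaic acid, 4-[(4-hydroxy-2-methoxy-6-pentylbenzoyl)oxy]-2-methoxy-6-pentylbenzoic acid | CCCCCc1cc(OC(=O)c2c(CCCCC)cc(O)cc2OC)cc(OC)c1C(=O)O | target

**Count**

Total steps: 11. Longest linear sequence: 8 steps (olivetol 8 through steps 4–11 to 20); the enyne alcohol branch (steps 1–3) joins at step 8.

**Steps most likely to fail**

Step 9 (carbonylative ring closure). The acyloxy group may take the 1,3-path to an allenyl ester that is carbonylated to a five-membered ketone or oligomerises. Alternatively the carbene may fail to close onto the electron-poor alkene, so that the alkyne is consumed unproductively. The fallback is the classical depside esterification, without carbonylation, and sets out from acid 13. Commercial olivetolic acid is benzylated at the carboxylate (BnBr, KHCO3, DMF) to benzyl 2,4-dihydroxy-6-pentylbenzoate F1. Acid 13 is activated with trifluoroacetic anhydride in toluene as 4-(benzyloxy)-2-methoxy-6-pentylbenzoic trifluoroacetic anhydride F2. F2 should acylate F1 at the free 4-hydroxyl, the 2-hydroxyl being chelated to the ester carbonyl. This gives 18, where the route is rejoined before step 10.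

Step 8 (esterification). Acyl transfer from the doubly ortho-substituted aroyl chloride may be slow, so that base-promoted prototropy at the acidic propargylic carbon (to an allene or a conjugated dienoate) overtakes ester formation. The fallback is a Mitsunobu esterification that sets out from alcohol 7 and acid 13 (PPh3, diisopropyl azodicarboxylate, toluene, 0 °C). The carboxylate then attacks the activated carbinol carbon, so the crowding at the acyl carbon no longer matters and the medium is neutral. The inversion is irrelevant for a racemate. It returns at 15 and makes no compound outside the list (F0).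

Step 2 (condensation). Self-condensation of heptanal and oligomerisation of the glyoxylate may outrun the cross-condensation, and the double bond may form without clean E control. The fallback is a Wittig olefination that sets out from glyoxylate 2. Hexyltriphenylphosphonium bromide is deprotonated (n-BuLi, THF, 0 °C) to hexylidene(triphenyl)phosphorane F3, which is formylated with ethyl formate to the stabilised ylide 2-(triphenylphosphoranylidene)heptanal F4. F4 and 2 in toluene should give the E enal ester directly, since stabilised ylides place the formyl group trans to the incoming substituent. The route is rejoined at 5.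

**Further compounds**

F1 | step 9 | benzyl 2,4-dihydroxy-6-pentylbenzoate | CCCCCc1cc(O)cc(O)c1C(=O)OCc1ccccc1
F2 | step 9 | 4-(benzyloxy)-2-methoxy-6-pentylbenzoic trifluoroacetic anhydride | CCCCCc1cc(OCc2ccccc2)cc(OC)c1C(=O)OC(=O)C(F)(F)F
F0 | step 8 | none | none
F3 | step 2 | hexylidene(triphenyl)phosphorane | CCCCCC=P(c1ccccc1)(c1ccccc1)c1ccccc1
F4 | step 2 | 2-(triphenylphosphoranylidene)heptanal | CCCCCC(C=O)=P(c1ccccc1)(c1ccccc1)c1ccccc1
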